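**Plan**
- Retrosynthesis: quinone 18 is traced back to the para-methoxyphenol 17 (oxidative demethylation). The benzene ring of 17 is then taken apart in one operation at three bonds: ring C–H to the neighbouring C–OMe carbon, the C–OH carbon to its methoxy-bearing neighbour, and the C–OH carbon to the chromanyl-bearing carbon. This gives carbene complex 15 (which also supplies the CO) and terminal alkyne 10.
- Enabling feature: in the 2,3-dimethoxy-1,4-benzoquinone ring the two carbonyl carbons C1 and C4 are para, C6 bears H and C5 bears the chroman. C1–C3 map onto a 1,2-dimethoxyvinyl(methoxy)carbene ligand, C4 onto a CO ligand, and C5/C6 onto a terminal alkyne in its normal insertion sense.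
- Forward order: pyran ring of the chromene (step 1), saturation to the chroman (step 3), CO2H to C≡CH (steps 4–7), carbene complex (step 8), then the carbocyclic six-membered ring last (step 9) and its oxidation to the quinone (step 10).
- Stereochemistry: the only stereocenter, C3 of the chroman (S in the target), is set by ligand-controlled asymmetric hydrogenation of acid 4 in step 3 and carried through untouched; its R/S letter alternates only because CIP priorities change.

Key step: step 9

Assumption: (Z)-1,2-dimethoxyethene is taken as purchasable, and the ligand antipode in step 3 is assigned by analogy with (E)-2-alkyl-3-arylacrylic acids and would be exchanged for its mirror image if the first run gave the (S)-acid.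

**Step 1**
Reactants: 1 2-hydroxy-4,5-dimethoxybenzaldehyde; 2 acrolein
Product: 3 6,7-dimethoxy-2H-chromene-3-carbaldehyde
Conditions: K2CO3, 1,4-dioxane, reflux
Reagents that add atoms: none
Why: Oxa-Michael addition of the phenoxide to acrolein followed by intramolecular aldol condensation onto the aryl aldehyde closes the pyran ring, the standard route from salicylaldehydes to 2H-chromene-3-carbaldehydes.

**Step 2**
Reactants: 3 6,7-dimethoxy-2H-chromene-3-carbaldehyde
Product: 4 6,7-dimethoxy-2H-chromene-3-carboxylic acid
Conditions: NaClO2, NaH2PO4, 2-methyl-2-butene (excess), t-BuOH/H2O, rt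
Reagents that add atoms: sodium chlorite, [Na+].[O-]Cl=O
Why: Pinnick oxidation should convert the enal into the acid without touching the ring alkene, the excess 2-methyl-2-butene trapping hypochlorous acid before it can chlorinate the electron-rich arene.

**Step 3**
Reactants: 4 6,7-dimethoxy-2H-chromene-3-carboxylic acid
Product: 5 (R)-6,7-dimethoxychromane-3-carboxylic acid
Conditions: H2 (50 bar), Ru(OAc)2[(S)-H8-BINAP] (1 mol %), MeOH, 40 °C
Reagents that add atoms: none
Why: Carboxylate-directed asymmetric hydrogenation of a trisubstituted α,β-unsaturated acid with a ruthenium dicarboxylate–atropisomeric diphosphine catalyst should add hydrogen to one face of C3=C4, so the chiral ligand sets the C3 stereocenter.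

**Step 4**
Reactants: 5 (R)-6,7-dimethoxychromane-3-carboxylic acid
Product: 6 (S)-(6,7-dimethoxychroman-3-yl)methanol
Conditions: BH3·SMe2, THF, 0 °C to rt; then MeOH
Reagents that add atoms: none
Why: Borane reduces the carboxylic acid chemoselectively through an acyloxyborane without enolization, so the α-stereocenter is retained.

**Step 5**
Reactants: 6 (S)-(6,7-dimethoxychroman-3-yl)methanol
Product: 7 (R)-6,7-dimethoxychromane-3-carbaldehyde
Conditions: Dess–Martin periodinane, NaHCO3, CH2Cl2, 0 °C to rt; crude aldehyde used at once
Reagents that add atoms: none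
Why: Buffered Dess–Martin oxidation stops at the aldehyde under non-basic conditions, which should avoid enolization and β-elimination of the aryloxy group at the α-stereocenter.

**Step 6**
Reactants: 7 (R)-6,7-dimethoxychromane-3-carbaldehyde
Product: 8 (S)-3-(2,2-dibromovinyl)-6,7-dimethoxychromane
Conditions: CBr4, PPh3, Zn, CH2Cl2, rt (ylide formation); then 7, 0 °C
Reagents that add atoms: carbon tetrabromide, BrC(Br)(Br)Br
Why: Corey–Fuchs dibromo-olefination with the preformed ylide Ph3P=CBr2 is an essentially neutral Wittig reaction at 0 °C, which protects the epimerizable α-center, and the product no longer has an acidic α-hydrogen.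

**Step 7**
Reactants: 8 (S)-3-(2,2-dibromovinyl)-6,7-dimethoxychromane
Product: 10 (S)-3-ethynyl-6,7-dimethoxychromane, via lithium acetylide 9 (not isolated)
Conditions: n-BuLi (2.2 equiv), THF, −78 °C; then H2O
Reagents that add atoms: none
Why: Bromine–lithium exchange and Fritsch–Buttenberg–Wiechell 1,2-hydrogen shift of the vinylidene carbenoid (second stage of the Corey–Fuchs alkyne synthesis) give the lithium acetylide, which is protonated on work-up, while the propargylic C–H is not acidic enough to be touched at −78 °C.

**Step 8**
Reactants: 11 (Z)-1,2-dimethoxyethene; 12 hexacarbonylchromium Cr(CO)6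
Product: 15 pentacarbonyl[(2Z)-1,2,3-trimethoxyprop-2-en-1-ylidene]chromium, via vinyllithium 13 (not isolated), via lithium acylchromate 14 (not isolated)
Conditions: t-BuLi, THF, −78 to −40 °C; Cr(CO)6, Et2O, −78 °C to rt; then Me3OBF4, CH2Cl2, 0 °C
Reagents that add atoms: trimethyloxonium tetrafluoroborate, C[O+](C)C.F[B-](F)(F)F
Why: α-Lithiation of the enol ether with retention of geometry, addition of the vinyllithium to a CO ligand of Cr(CO)6 and O-methylation of the acylchromate is the classical Fischer carbene complex synthesis, expected to work here by analogy with other α-alkoxyvinyllithium reagents such as lithiated dihydropyran and 1,4-dioxene.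

**Step 9**
Reactants: 10 (S)-3-ethynyl-6,7-dimethoxychromane; 15 pentacarbonyl[(2Z)-1,2,3-trimethoxyprop-2-en-1-ylidene]chromium
Product: 17 (S)-6-(6,7-dimethoxychroman-3-yl)-2,3,4-trimethoxyphenol, via Cr(CO)3 arene complex 16 (not isolated)
Conditions: 15 (1.3 equiv), THF, 55 °C, argon; then air, rt
Reagents that add atoms: none
Why: Thermal loss of one cis-CO from 15 lets the alkyne coordinate and insert into the Cr=C bond to give an η3-vinylcarbene, CO insertion gives an η4-dienylketene, and 6π electrocyclization onto the CH(OMe) terminus of the dimethoxyvinyl group followed by enolization gives the phenol as its Cr(CO)3 complex, which air sets free. This is the Dötz benzannulation of an alkenyl(alkoxy)carbene complex of zerovalent chromium with a terminal alkyne, its closest precedents being benzannulations of α-alkoxyalkenyl complexes. The benzene ring, the only ring closed, closes by disrotatory 6π electrocyclization of the dienylketene in a formal [3+2+1] assembly that makes three C–C bonds: ring C–H to the carbene carbon, the CH(OMe) vinyl carbon to the CO carbon, and the CO carbon to the chromanyl-bearing alkyne carbon. No stereocenter is created, and the C3 center of 10 is propargylic before and benzylic after the reaction and takes no part. The selectivity needed is the sense of alkyne insertion, which should put the secondary alkyl group next to the CO-derived C–OH carbon and the alkyne hydrogen next to the carbene-derived C–OMe carbon because the bulkier alkyne terminus avoids the carbene carbon, together with phenol formation over cyclopentannulation, cyclobutenone or furan formation, which alkenyl complexes in THF favor.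

**Step 10**
Reactants: 17 (S)-6-(6,7-dimethoxychroman-3-yl)-2,3,4-trimethoxyphenol
Product: 18 (S)-5-(6,7-dimethoxychroman-3-yl)-2,3-dimethoxycyclohexa-2,5-diene-1,4-dione
Conditions: PhI(OAc)2, MeCN/H2O, 0 °C
Reagents that add atoms: water, O
Why: A phenol with a para-methoxy group should be oxidized by the trivalent iodine reagent to the para-quinone (water attacks the methoxy-bearing carbon and methanol leaves, removing the O-methyl helper that came from the carbene carbon), while the chroman arene, which has no free hydroxyl group, should react far more slowly and the neutral medium leaves the C3–H next to the quinone alone.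

**Compound list**
1 | 2-hydroxy-4,5-dimethoxybenzaldehyde | O=Cc1cc(OC)c(OC)cc1O | starting material
2 | acrolein | C=CC=O | starting material
3 | 6,7-dimethoxy-2H-chromene-3-carbaldehyde | O=CC1=Cc2cc(OC)c(OC)cc2OC1 | intermediate
4 | 6,7-dimethoxy-2H-chromene-3-carboxylic acid | OC(=O)C1=Cc2cc(OC)c(OC)cc2OC1 | intermediate
5 | (R)-6,7-dimethoxychromane-3-carboxylic acid | OC(=O)[C@H]1COc2cc(OC)c(OC)cc2C1 | intermediate
6 | (S)-(6,7-dimethoxychroman-3-yl)methanol | OC[C@H]1COc2cc(OC)c(OC)cc2C1 | intermediate
7 | (R)-6,7-dimethoxychromane-3-carbaldehyde | O=C[C@H]1COc2cc(OC)c(OC)cc2C1 | intermediate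
8 | (S)-3-(2,2-dibromovinyl)-6,7-dimethoxychromane | BrC(Br)=C[C@H]1COc2cc(OC)c(OC)cc2C1 | intermediate
9 | lithium acetylide of 10, (S)-[(6,7-dimethoxychroman-3-yl)ethynyl]lithium | [Li]C#C[C@H]1COc2cc(OC)c(OC)cc2C1 | intermediate
10 | (S)-3-ethynyl-6,7-dimethoxychromane | C#C[C@H]1COc2cc(OC)c(OC)cc2C1 | intermediate
11 | (Z)-1,2-dimethoxyethene | CO/C=C\OC | starting material
12 | hexacarbonylchromium, Cr(CO)6 | O=C=[Cr](=C=O)(=C=O)(=C=O)(=C=O)=C=O | starting material
13 | (Z)-1,2-dimethoxyvinyllithium | CO/C=C(\OC)[Li] | intermediate
14 | lithium pentacarbonyl[(2Z)-2,3-dimethoxyprop-2-enoyl]chromate, drawn as the lithium oxycarbene | CO/C=C(\OC)C(O[Li])=[Cr](=C=O)(=C=O)(=C=O)(=C=O)=C=O | intermediate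
15 | pentacarbonyl[(2Z)-1,2,3-trimethoxyprop-2-en-1-ylidene]chromium | CO/C=C(\OC)C(OC)=[Cr](=C=O)(=C=O)(=C=O)(=C=O)=C=O | intermediate
16 | tricarbonylchromium η6-complex of phenol 17, drawn as arene plus Cr(CO)3 fragment | COc1cc([C@H]2COc3cc(OC)c(OC)cc3C2)c(O)c(OC)c1OC.O=C=[Cr](=C=O)=C=O | intermediate
17 | (S)-6-(6,7-dimethoxychroman-3-yl)-2,3,4-trimethoxyphenol | COc1cc([C@H]2COc3cc(OC)c(OC)cc3C2)c(O)c(OC)c1OC | intermediate
18 | (S)-5-(6,7-dimethoxychroman-3-yl)-2,3-dimethoxycyclohexa-2,5-diene-1,4-dione | COC1=C(OC)C(=O)C([C@H]2COc3cc(OC)c(OC)cc3C2)=CC1=O | target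

**Step count**
Total: 10 steps. Longest linear sequence: 9 steps (steps 1–7, 9 and 10, from aldehyde 1); the carbene branch is step 8 alone.

**Steps most likely to fail**

1. Step 9. The carbene ligand carries three donor methoxy groups, so CO loss may be slow and the vinylcarbene or ketene intermediates may drain into furan, cyclobutenone or five-membered-ring products, or complex 15 may decay before it inserts the alkyne. The fallback builds the quinone ring from a four-membered ring instead and also makes complex 15 and step 10 unnecessary. It sets out from alkyne 10: deprotonation with n-BuLi (THF, −78 °C) regenerates acetylide 9, and 1,2-addition to dimethyl squarate (3,4-dimethoxycyclobut-3-ene-1,2-dione) should give 4-{[(3S)-6,7-dimethoxychroman-3-yl]ethynyl}-4-hydroxy-2,3-dimethoxycyclobut-2-en-1-one F1 as a mixture of carbinol epimers. Heating this in p-xylene at reflux should bring about the Moore rearrangement (4π ring opening to the enynylketene, ring closure to the aryl/phenoxyl diradical, hydrogen transfer from O–H) and give the quinone directly; an alkyl-substituted alkyne favors the six-membered ring. The fallback comes back to the route at target 18.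

2. Step 3. Facial discrimination of the C3=C4 bond by the catalyst may be insufficient, or hydrogen may be delivered to the opposite face. The fallback replaces asymmetric catalysis by resolution and sets out from acid 4. Hydrogenation over Pd/C (H2, EtOAc) should give racemic 6,7-dimethoxychromane-3-carboxylic acid F2. Crystallization from ethanol with the enantiomer of 1-phenylethylamine that gives the less soluble salt of the (R)-acid should enrich 1-phenylethylammonium (R)-6,7-dimethoxychromane-3-carboxylate F3. Acidification with aqueous HCl returns the route at acid 5.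

3. Step 5, together with the use of 7 in step 6. Aldehyde 7 may lose configuration by enolization, or by reversible β-elimination of the aryloxide and oxa-Michael re-closure, before it is consumed. The fallback installs the stereocenter after the benzannulation, so that no enolizable chiral intermediate exists, and sets out from chromene aldehyde 3. Homologation with dimethyl (1-diazo-2-oxopropyl)phosphonate (K2CO3, MeOH) should give 3-ethynyl-6,7-dimethoxy-2H-chromene F4. Benzannulation of this enyne with 15 as in step 9, but with Ac2O and Et3N present, should give 6-(6,7-dimethoxy-2H-chromen-3-yl)-2,3,4-trimethoxyphenyl acetate F5; the acetate keeps the ortho oxygen from adding to the chromene double bond. Hydrogenation of the trisubstituted C3=C4 bond with H2 and a cationic iridium phosphine–oxazoline catalyst such as [Ir(cod)(tBu-PHOX)][B(C6H3(CF3)2)4] in CH2Cl2, a reaction type known for 3-aryl-2H-chromenes, should give (S)-6-(6,7-dimethoxychroman-3-yl)-2,3,4-trimethoxyphenyl acetate F6, the ligand antipode being matched to the S product. Methanolysis (K2CO3, MeOH) comes back to the route at phenol 17.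

**Further compounds**
F1 | step 9 | 4-{[(3S)-6,7-dimethoxychroman-3-yl]ethynyl}-4-hydroxy-2,3-dimethoxycyclobut-2-en-1-one (both carbinol epimers) | COC1=C(OC)C(O)(C#C[C@H]2COc3cc(OC)c(OC)cc3C2)C1=O
F2 | step 3 | racemic 6,7-dimethoxychromane-3-carboxylic acid | OC(=O)C1COc2cc(OC)c(OC)cc2C1
F3 | step 3 | 1-phenylethylammonium (R)-6,7-dimethoxychromane-3-carboxylate (amine as a single enantiomer, its stereocenter left unspecified in the SMILES) | [O-]C(=O)[C@H]1COc2cc(OC)c(OC)cc2C1.CC([NH3+])c1ccccc1
F4 | step 5 | 3-ethynyl-6,7-dimethoxy-2H-chromene | C#CC1=Cc2cc(OC)c(OC)cc2OC1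
F5 | step 5 | 6-(6,7-dimethoxy-2H-chromen-3-yl)-2,3,4-trimethoxyphenyl acetate | COc1cc(C2=Cc3cc(OC)c(OC)cc3OC2)c(OC(C)=O)c(OC)c1OC
F6 | step 5 | (S)-6-(6,7-dimethoxychroman-3-yl)-2,3,4-trimethoxyphenyl acetate | COc1cc([C@H]2COc3cc(OC)c(OC)cc3C2)c(OC(C)=O)c(OC)c1OC
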